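## Structural features

The target is a C2-symmetric macrocyclic dimer of 3-methylquinolizidin-2-one. In each half, ring A is a piperidine (N5, C6–C9, C9a) and ring B a 4-piperidone (N5, C4, C3, C2, C1, C9a), fused through N5–C9a. Two pentamethylene chains join the halves head to tail, C9 of one to C1 of the other, so that C1, C9a, C9 and five CH2 groups of each half form a 16-membered carbocycle. Each half has four stereocentres (1R,3R,9S,9aS): C1, C9a and C9 are contiguous and C3 lies across the C2 carbonyl from C1. H-9 and H-9a are trans and H-1 and H-9a cis, so in the trans-fused chair–chair form the C9 chain and the C3 methyl are equatorial and the C1 chain axial, which avoids a syn-pentane contact between the two chains. C1 and C3 are enolisable, C9a is the β-carbon of a β-amino ketone (retro-Michael or retro-Mannich opening), and the tertiary amines are oxidisable; only C9 is configurationally locked. The real difficulties are the 16-membered ring, whose closure must form a C–C bond at C1, and the absolute configuration of the C9/C9a pair; C1 and C3 can be left to thermodynamic control at the end. The key step exploits ring B: C2 is a carbonyl carbon bonded to C1 and to the C3(CH3)–C4 unit that ends on N5, which is an ester carbon plus the three carbons of a propyl Grignard reagent, joined as a cyclopropanol and later opened toward N5.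

## Logic of the disconnections

21 to 19: both N5–C4 bonds are cut. N5–C4–C3–C2=O is a β-amino ketone, the retron of amine alkylation or conjugate addition. Both bicyclic halves become piperidines with an open side chain, and C1 and C3 become an equilibration problem. The forward step needs a secondary amine that is free only at that moment, and a base treatment that settles C1 and C3.

19 to 18 to 16: the C4–Br bond is reconnected to C2 as the C2–C4 bond of a cyclopropanol, and the N-carbamate is traced back to N-benzyl. The strained ring stores the ketone and the electrophilic C4 with C3 already methylated. The forward opening must cleave C2–C4 and not C2–C3, the nitrogen must not be oxidisable during bromination, and the hydrogenolysis must spare the cyclopropanols.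

16 to 14 and 15: C2–C3 and C2–C4 are cut in both halves (four C–C bonds). C3, C4 and the methyl group then come from one three-carbon reagent and what remains is a symmetric diester. The forward step must run twice at hindered, α-branched esters without enolising C1 and in the presence of basic nitrogen.

14 to 12 (twice, through 13): both C1–CH2 chain bonds are cut. C1 is α to an ester, so it is a natural enolate carbon, and the symmetry reduces the macrocycle to one monomer. The forward step must favour dimerisation and 16-membered ring closure over oligomerisation, and the nitrogen β to the enolate must not be a leaving group, hence N-benzyl and not a carbamate at this stage.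

12 to 11 to 9: the C–I bond is traced to C–OH, and the C1 methylene is excised so that the carboxyl carbon sits directly on C9a. In that form C9a is epimerisable and the ring is a hydrogenated picolinate. The forward step is a one-carbon homologation that must keep the C9a configuration and should avoid diazomethane.

9 to 8 to 6 to 5 to 4: the O-silyl and N-benzyl groups (from 7) are removed, then the absolute configuration is traced to a resolution and the trans relationship to an epimerisation at C9a. This requires that the trans isomer of the N–H piperidine is favoured at equilibrium and that a diastereomeric salt crystallises.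

4 to 3 to 1 and 2: ring A is traced back to a pyridine and the C9–chain bond is cut as an sp2–sp coupling. Two commercial compounds remain, and the 3-bromo substituent defines both the future C9 and the chain length. The cis selectivity of the hydrogenation is acceptable because of the later epimerisation.

## Other disconnections considered

Alternative 1: The cut is the C9–C9a bond of ring A. In the forward step LiN(iPr)2 would deprotonate the methylene between nitrogen and the tert-butyl ester of the alkenylaziridine A2. The carbanion would bond to the far alkene carbon (the future C9) while the allylic aziridine C–N bond breaks, an aza-[2,3]-Wittig shift driven by release of ring strain, giving the tetrahydropyridine A1.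
- In its favour: the shift is concerted and suprafacial, so one aziridine stereocentre would be translated into both C9 and C9a. No resolution and no epimerisation are needed. On absolute control of the C9/C9a pair without discarding half the material it is better than the chosen plan.
- Against it here: it solves only ring A, which the chosen plan obtains from a pyridine in two operations. A2 needs a multistep enantioselective preparation with a defined alkene geometry. A2 is drawn with the Z alkene that an envelope transition state with the ester turned away from the aziridine CH2 would need for a trans product; this rests on a model and would have to be secured first. A1 still lacks the carbon between C9a and the carboxyl group, and its ring alkene must be hydrogenated.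
- Comparison: structurally, A1 maps onto 6 after hydrogenation and ester exchange, so it is another entry to the same intermediate and not another way to ring B or the macrocycle. Mechanistically, a stereospecific sigmatropic shift stands against thermodynamic epimerisation plus resolution. In step count it is longer by the preparation of A2 and equal to the chosen plan in everything after 6.

Alternative 2: The cuts are C1–C2 and N5–C4 in both halves, with the macrocycle already present as the bis(cyclic imine) A4. In the forward step LiN(iPr)2 would turn each imine into its azaenolate at C1, acylation by the chloro ester A5 would form C1–C2, and the enaminone nitrogen would then displace chloride to form N5–C4, giving the bis(vinylogous amide) A3.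
- In its favour: as in the chosen plan, one small reagent supplies C2, C3, the methyl group and C4, but both ring-B bonds form in one operation and nitrogen needs no protecting group. From the macrocycle to the target it needs only the annulation and a reduction, against four steps from 14 to 21. On step count after the macrocycle and on protecting-group economy it is equal or better.
- Against it here: C9 is the α-carbon of the imine, so imine–enamine tautomerism or deprotonation on that side would erase the one centre that cannot be repaired later. A5 has an acidic α-hydrogen and a β-leaving group, so loss of HCl under the basic conditions is a likely diversion, and conjugate addition to the resulting acceptor would join C1 to C4 instead of C2. The tetrasubstituted C1=C9a bond of A3 must then be reduced with control of C9a relative to C9, and vinylogous amides are reluctant acceptors.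
- Comparison: structurally, C1 and C9a are carried at the sp2 level and set late, whereas the chosen plan fixes C9 and C9a before the macrocycle and leaves only enolisable centres for the end. Mechanistically, it is a polar acylation and alkylation with a base-sensitive electrophile, against a titanium-mediated cyclopropanation that tolerates the amine and does not enolise C1. In step economy it is potentially better after the macrocycle, but A4 needs its own macrocyclisation, which is no easier.

Alternative 3: The cuts are the two chain C–C bonds between the third and fourth carbons counted from C9; each is replaced by a CH2–SO2–CH2 bridge in the 18-membered bis(sulfone) A7. In the forward step KOH, CCl4 and tert-butanol would halogenate next to sulfur, and 1,3-elimination with extrusion of the SO2 unit would form both C=C bonds and contract the ring to the 16-membered diene A6 (double Ramberg–Bäcklund reaction).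
- In its favour: the macrocycle would be closed by thiolate alkylation, which is more dependable at high dilution than the enolate C-alkylation of step 9. On the ring-closing event itself this plan is the better one. Both quinolizidinone halves are complete, rigid bicycles before they are joined, so C1, C3 and C9a can be set and checked on a monomer.
- Against it here: each half must be a fully elaborated bicyclic lactam ketal with two different sulfur-bearing arms, a much longer monomer synthesis. Four atoms are introduced only to be excised. Carbene generated from CCl4 can add to the new alkenes. After A6, alkene hydrogenation, lactam reduction and ketal hydrolysis remain.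
- Comparison: structurally, it cuts the least functionalised part of the molecule and gains no stereochemical simplification, whereas the chosen plan cuts next to functional groups. Mechanistically, a reliable extrusion stands against an enolate macrocyclisation that is the weak point of the chosen route. In step economy it is clearly longer.

Key step: step 10

Remarks on the chemistry:
- Structures: 14 and 16 are drawn with the same configuration at C1, C9 and C9a as 21 (R, S, S in every half).
- Nitrogen: a benzyl group left on N5 through ring opening and closure would be oxidised by the brominating agent and would end as a quaternary β-ammonium ketone that eliminates readily. Benzyl is therefore exchanged for Boc after the key step, and ring B is closed by the free secondary amine.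
- Homologation: the chain extension at C9a uses the Kowalski homologation, because activating an α-(dialkylamino) acid invites decarbonylation and diazomethane is a hazard.
- C1: 13, 14 and 16–20 are written with the 1R configuration that 21 needs. Enolate alkylation beside a β-amino centre may favour the C1 epimer instead; it would be carried along, because step 13 equilibrates C1.
- Cyclopropanols: only the cis arrangement within each cyclopropanol is controlled. 16–18, and C3 of 19–20, are diastereomer mixtures of which one is drawn; all converge in step 13.

## Route

Step 1
Reactants: 1 methyl 3-bromopyridine-2-carboxylate; 2 pent-4-yn-1-ol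
Product: 3 methyl 3-(5-hydroxypent-1-yn-1-yl)pyridine-2-carboxylate
Conditions: PdCl2(PPh3)2 (3 mol%), CuI (5 mol%), Et3N, THF, 50 °C
Reagents that add atoms: none
Why: Sonogashira coupling of an electron-poor 3-bromopyridine with a terminal alkyne; the free primary alcohol is tolerated and all five chain carbons are installed at the future C9.

Step 2
Reactants: 3 methyl 3-(5-hydroxypent-1-yn-1-yl)pyridine-2-carboxylate
Product: 4 methyl (2RS,3SR)-3-(5-hydroxypentyl)piperidine-2-carboxylate (cis, racemic)
Conditions: H2 (4 bar), PtO2, AcOH, rt
Reagents that add atoms: none
Why: Heterogeneous hydrogenation saturates the alkyne and the protonated pyridine; the ring hydrogens are delivered from the catalyst face, so C2 and C3 should come out cis (relative configuration only).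

Step 3
Reactants: 4 methyl (2RS,3SR)-3-(5-hydroxypentyl)piperidine-2-carboxylate
Product: 5 methyl (2RS,3RS)-3-(5-hydroxypentyl)piperidine-2-carboxylate (trans, racemic)
Conditions: NaOMe (0.5 equiv), MeOH, reflux
Reagents that add atoms: none
Why: Base-mediated epimerisation α to the ester inverts C2 (the future C9a) through the enolate; the trans, diequatorial isomer of the N–H piperidine should dominate at equilibrium, and C3 is not acidic. Residual cis isomer is removed by chromatography or in step 4.

Step 4
Reactants: 5 methyl (2RS,3RS)-3-(5-hydroxypentyl)piperidine-2-carboxylate
Product: 6 methyl (2S,3S)-3-(5-hydroxypentyl)piperidine-2-carboxylate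
Conditions: O,O′-dibenzoyltartaric acid (1 equiv) as a single enantiomer, EtOH, recrystallise; then aq. Na2CO3, CH2Cl2
Reagents that add atoms: none
Why: Classical resolution by diastereomeric salt crystallisation fixes the absolute configuration of C9 and C9a; the acid is used in whichever hand makes the salt of the (2S,3S) amine the less soluble one. X-ray diffraction of the crystalline salt would establish which enantiomer it holds.

Step 5
Reactants: 6 methyl (2S,3S)-3-(5-hydroxypentyl)piperidine-2-carboxylate; 7 benzyl bromide
Product: 8 methyl (2S,3S)-1-benzyl-3-(5-hydroxypentyl)piperidine-2-carboxylate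
Conditions: K2CO3, MeCN, rt → 50 °C
Reagents that add atoms: benzyl bromide (7), BrCc1ccccc1
Why: SN2 N-alkylation of the secondary amine, which is far more nucleophilic than the primary alcohol. The resulting tertiary amine tolerates the organolithium, enolate and titanium steps and cannot leave from a β-amino ester enolate.

Step 6
Reactants: 8 methyl (2S,3S)-1-benzyl-3-(5-hydroxypentyl)piperidine-2-carboxylate
Product: 9 methyl (2S,3S)-1-benzyl-3-[5-(tert-butyldimethylsilyloxy)pentyl]piperidine-2-carboxylate
Conditions: TBSCl, imidazole, CH2Cl2, rt
Reagents that add atoms: tert-butyldimethylsilyl chloride, CC(C)(C)[Si](C)(C)Cl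
Why: Standard silylation of the primary alcohol, so that no alkoxide is present during the homologation.

Step 7
Reactants: 9 methyl (2S,3S)-1-benzyl-3-[5-(tert-butyldimethylsilyloxy)pentyl]piperidine-2-carboxylate
Product: 11 methyl 2-[(2R,3S)-1-benzyl-3-(5-hydroxypentyl)piperidin-2-yl]acetate, via silyl ether of the homologated ester 10 (not isolated)
Conditions: CH2Br2, lithium 2,2,6,6-tetramethylpiperidide, THF, −78 °C; LiN(SiMe3)2, −78 °C; n-BuLi, −78 °C → rt; then HCl/MeOH, 0 °C → rt
Reagents that add atoms: dibromomethane, BrCBr; methanol, CO
Why: Kowalski ester homologation, known for N,N-dialkyl α-amino esters: LiCHBr2 adds to the ester, Br/Li exchange on the dibromo ketone enolate triggers rearrangement to the ynolate with 1,2-shift of the piperidin-2-yl group (retention at C9a), and acidic methanol gives the methyl ester through the ketene. The same acidic methanol cleaves the silyl ether.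

Step 8
Reactants: 11 methyl 2-[(2R,3S)-1-benzyl-3-(5-hydroxypentyl)piperidin-2-yl]acetate
Product: 12 methyl 2-[(2R,3S)-1-benzyl-3-(5-iodopentyl)piperidin-2-yl]acetate
Conditions: I2, PPh3, imidazole, CH2Cl2, 0 °C
Reagents that add atoms: iodine, [I][I]
Why: Appel-type iodination of the primary alcohol under neutral conditions; the amino iodide is used at once so that N-quaternisation cannot compete.

Step 9
Reactants: 12 methyl 2-[(2R,3S)-1-benzyl-3-(5-iodopentyl)piperidin-2-yl]acetate (two molecules)
Product: 14 C2-symmetric 16-membered macrocyclic bis(N-benzylpiperidine) dimethyl diester, via open-chain iodo diester 13 (not isolated)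
Conditions: LiN(iPr)2 (1.1 equiv), THF, −78 °C, 5 mM; DMPU, −78 → −10 °C
Reagents that add atoms: none
Why: C-alkylation of the lithium ester enolate by the primary iodide, first between two molecules and then within 13 to close the 16-membered ring; self-alkylation within one monomer would need an eight-membered ring and should be slow. C1 is formed here under substrate control from C9a; its configuration is not relied upon, because step 13 equilibrates it.

Step 10
Reactants: 14 C2-symmetric 16-membered macrocyclic bis(N-benzylpiperidine) dimethyl diester; 15 propylmagnesium bromide
Product: 16 macrocyclic bis(N-benzylpiperidine) with a (1R,2R)-1-hydroxy-2-methylcyclopropyl group on each C1 (cis-cyclopropanols)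
Conditions: Ti(OiPr)4 (2.4 equiv), PrMgBr (8 equiv, added over 2 h), THF, 0 °C → rt
Reagents that add atoms: propylmagnesium bromide (15), CCC[Mg]Br
Why: Two equivalents of PrMgBr alkylate Ti(OiPr)4, and the dipropyltitanium species loses propane by β-hydride elimination to give the titanacyclopropane of propene, a 1,2-dicarbanion equivalent. The ester carbonyl of 14 inserts into a Ti–C bond, most likely the less hindered Ti–CH2 bond (forming C2–C4); methoxide is expelled to leave a β-titanio ketone, and the remaining Ti–C3 bond adds to that ketone (forming C2–C3). This is the Kulinkovich hydroxycyclopropanation, known for α-branched esters and for esters carrying tertiary amines; each cyclopropane closes by a 3-exo-trig addition of the carbon–titanium bond to the carbonyl group. C2 and C3 of each cyclopropane are set relative to each other in that ring-closing step, which with homologues of EtMgBr is known to place the substituent from the ester (here C1) and the methyl group cis. The face of the ester used relative to the existing C1 centre is not controlled, so 16 is expected as a mixture of cis-cyclopropanol diastereomers that all lead to the same enolisable C3 later. The step needs twofold cyclopropanation to win over simple Grignard addition and over enolisation at C1. Slow addition of the Grignard reagent and a full equivalent of titanium per ester keep free PrMgBr low, and the alkyltitanium species are too weakly basic to deprotonate C1; the tertiary benzylamines are spectators.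

Step 11
Reactants: 16 macrocyclic bis(N-benzylpiperidine) bis(cis-2-methylcyclopropanol)
Product: 18 N,N′-di-Boc macrocyclic bis(cis-2-methylcyclopropanol), via N-debenzylated bis(cyclopropanol) 17 (not isolated)
Conditions: H2 (1 atm), Pd(OH)2/C, Boc2O, EtOAc/MeOH, rt
Reagents that add atoms: di-tert-butyl dicarbonate, CC(C)(C)OC(=O)OC(=O)OC(C)(C)C
Why: Hydrogenolysis of the benzylic C–N bonds with in situ carbamate formation; tertiary cyclopropanols should be inert to hydrogen over palladium in neutral medium, and the carbamate makes nitrogen inert to NBS in step 12.

Step 12
Reactants: 18 N,N′-di-Boc macrocyclic bis(cis-2-methylcyclopropanol)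
Product: 19 N,N′-di-Boc macrocyclic bis[(2S)-3-bromo-2-methylpropanoyl] compound (bis(β-bromo ketone))
Conditions: NBS (2.2 equiv), CH2Cl2, 0 °C, dark
Reagents that add atoms: N-bromosuccinimide, O=C1CCC(=O)N1Br
Why: Electrophilic ring opening of cyclopropanols by NBS: bromine attacks the least substituted ring carbon C4 and the C2–C4 bond breaks, giving the β-bromo ketone with the C2–C3 bond and the methyl group untouched.

Step 13
Reactants: 19 N,N′-di-Boc macrocyclic bis(β-bromo ketone)
Product: 21 CNP0268544.9, via bis(amino β-bromo ketone) bis(trifluoroacetate) 20 (not isolated)
Conditions: TFA, CH2Cl2, 0 °C → rt; evaporate; K2CO3, MeCN, rt; then MeOH, 45 °C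
Reagents that add atoms: none
Why: Acid removes both Boc groups; on neutralisation each secondary amine forms N5–C4, either by 6-exo-tet displacement of bromide or, after E1cB loss of HBr, by 6-endo-trig aza-Michael addition. Carbonate in methanol then equilibrates C3 and C1 α to the ketone to the most stable arrangement (C3 methyl equatorial, C1 chain axial and clear of the C9 chain), which is 21. C9 is untouched, and the mild base should leave C9a trans to it.

## Compound list

1 | methyl 3-bromopyridine-2-carboxylate | COC(=O)c1ncccc1Br | starting material
2 | pent-4-yn-1-ol | C#CCCCO | starting material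
3 | methyl 3-(5-hydroxypent-1-yn-1-yl)pyridine-2-carboxylate | COC(=O)c1ncccc1C#CCCCO | intermediate
4 | methyl (2RS,3SR)-3-(5-hydroxypentyl)piperidine-2-carboxylate (cis, racemic; 2R,3S enantiomer drawn) | COC(=O)[C@@H]1NCCC[C@@H]1CCCCCO | intermediate
5 | methyl (2RS,3RS)-3-(5-hydroxypentyl)piperidine-2-carboxylate (trans, racemic; 2S,3S enantiomer drawn) | COC(=O)[C@H]1NCCC[C@@H]1CCCCCO | intermediate
6 | methyl (2S,3S)-3-(5-hydroxypentyl)piperidine-2-carboxylate | COC(=O)[C@H]1NCCC[C@@H]1CCCCCO | intermediate
7 | benzyl bromide | BrCc1ccccc1 | starting material
8 | methyl (2S,3S)-1-benzyl-3-(5-hydroxypentyl)piperidine-2-carboxylate | COC(=O)[C@H]1N(Cc2ccccc2)CCC[C@@H]1CCCCCO | intermediate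
9 | methyl (2S,3S)-1-benzyl-3-[5-(tert-butyldimethylsilyloxy)pentyl]piperidine-2-carboxylate | COC(=O)[C@H]1N(Cc2ccccc2)CCC[C@@H]1CCCCCO[Si](C)(C)C(C)(C)C | intermediate
10 | methyl 2-[(2R,3S)-1-benzyl-3-[5-(tert-butyldimethylsilyloxy)pentyl]piperidin-2-yl]acetate (not isolated) | COC(=O)C[C@H]1N(Cc2ccccc2)CCC[C@@H]1CCCCCO[Si](C)(C)C(C)(C)C | intermediate
11 | methyl 2-[(2R,3S)-1-benzyl-3-(5-hydroxypentyl)piperidin-2-yl]acetate | COC(=O)C[C@H]1N(Cc2ccccc2)CCC[C@@H]1CCCCCO | intermediate
12 | methyl 2-[(2R,3S)-1-benzyl-3-(5-iodopentyl)piperidin-2-yl]acetate | COC(=O)C[C@H]1N(Cc2ccccc2)CCC[C@@H]1CCCCCI | intermediate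
13 | methyl (2R)-7-[(2R,3S)-1-benzyl-2-(2-methoxy-2-oxoethyl)piperidin-3-yl]-2-[(2S,3S)-1-benzyl-3-(5-iodopentyl)piperidin-2-yl]heptanoate (open-chain head-to-tail dimer, not isolated) | COC(=O)C[C@H]1N(Cc2ccccc2)CCC[C@@H]1CCCCC[C@@H](C(=O)OC)[C@H]3N(Cc4ccccc4)CCC[C@@H]3CCCCCI | intermediate
14 | 16-membered carbocycle fused at two opposite C–C bonds (C9a–C9) to (2S,3S)-1-benzylpiperidines, with CO2Me on each ring carbon C1 (R) next to C9a; the two C1–(CH2)5–C9 tethers run head to tail | COC(=O)[C@@H]1CCCCC[C@H]2CCCN(Cc3ccccc3)[C@@H]2[C@H](C(=O)OC)CCCCC[C@H]4CCCN(Cc5ccccc5)[C@@H]41 | intermediate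
15 | propylmagnesium bromide | CCC[Mg]Br | starting material
16 | as 14, with each CO2Me replaced by a (1R,2R)-1-hydroxy-2-methylcyclopropyl group (methyl cis to C1, trans to OH; one diastereomer of the mixture drawn) | C[C@@H]6C[C@]6(O)[C@@H]1CCCCC[C@H]2CCCN(Cc3ccccc3)[C@@H]2[C@H]([C@@]7(O)C[C@H]7C)CCCCC[C@H]4CCCN(Cc5ccccc5)[C@@H]41 | intermediate
17 | N-debenzylated bis(cyclopropanol), both nitrogens N–H (not isolated) | C[C@@H]6C[C@]6(O)[C@@H]1CCCCC[C@H]2CCCN[C@@H]2[C@H]([C@@]7(O)C[C@H]7C)CCCCC[C@H]4CCCN[C@@H]41 | intermediate
18 | N,N′-di-Boc bis(cyclopropanol) | C[C@@H]6C[C@]6(O)[C@@H]1CCCCC[C@H]2CCCN(C(=O)OC(C)(C)C)[C@@H]2[C@H]([C@@]7(O)C[C@H]7C)CCCCC[C@H]4CCCN(C(=O)OC(C)(C)C)[C@@H]41 | intermediate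
19 | N,N′-di-Boc macrocycle with a (2S)-3-bromo-2-methylpropanoyl group on each C1 | C[C@H](CBr)C(=O)[C@@H]1CCCCC[C@H]2CCCN(C(=O)OC(C)(C)C)[C@@H]2[C@H](C(=O)[C@H](C)CBr)CCCCC[C@H]4CCCN(C(=O)OC(C)(C)C)[C@@H]41 | intermediate
20 | bis(amino β-bromo ketone) as its bis(trifluoroacetate) salt (not isolated) | C[C@H](CBr)C(=O)[C@@H]1CCCCC[C@H]2CCCN[C@@H]2[C@H](C(=O)[C@H](C)CBr)CCCCC[C@H]4CCCN[C@@H]41.OC(=O)C(F)(F)F.OC(=O)C(F)(F)F | intermediate
21 | CNP0268544.9, C2-symmetric 16-membered bis(3-methylquinolizidin-2-one), (1R,3R,9S,9aS) in each half | C[C@@H]1CN2CCC[C@@H]3CCCCC[C@H]4C(=O)[C@H](C)CN5CCC[C@H](CCCCC[C@@H](C1=O)[C@H]32)[C@@H]45 | target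

Total step count: 13. Longest linear sequence: 13 steps (the route is linear; 12 enters step 9 twice).

## Least certain steps

Step 10 (key step).
- Most likely to go wrong: incomplete twofold cyclopropanation, or direct addition of PrMgBr to the hindered α-branched esters, because the methyl-substituted titanacyclopropane is less reactive than the parent and must react twice in one molecule.
- Fallback, from 14 back to the route at 21: each ester of 14 is converted with MeNH(OMe)·HCl and iPrMgCl (THF, −20 °C) into the bis(N-methoxy-N-methylamide) F1. EtMgBr gives the bis(ethyl ketone) F2, and hydrogenolysis (H2, Pd(OH)2/C, MeOH) gives the bis(amino ketone) F3. Aqueous formaldehyde in MeOH/AcOH at 60 °C then closes both B rings by intramolecular Mannich reaction: the iminium forms on N5, the C3 enol carbon attacks, and formaldehyde supplies C4 (closure through C1 would need a four-membered ring). The base equilibration of step 13 gives 21.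

Step 9.
- Most likely to go wrong: oligomerisation outrunning the 16-membered ring closure, since both events are the same bimolecular reaction and only dilution separates them. Poor or reversed facial selectivity at C1 is also possible but is corrected in step 13.
- Fallback, from 11 and 12 back to the route at 14: 11 is converted into its alkoxide–enolate (2.1 equiv LiN(iPr)2, THF, −78 °C; the alkoxide is a bystander) and C-alkylated at normal concentration with one equivalent of 12 to give the open-chain hydroxy diester F4. Appel iodination (I2, PPh3, imidazole) gives 13, now isolated. Slow addition of 13 to LiN(SiMe3)2 in THF/DMPU at 1 mM closes the ring to 14.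

Step 7.
- Most likely to go wrong: deprotonation at C9a by the amide bases before LiCHBr2 adds, with loss of the trans relationship, or a sluggish carbenoid rearrangement for this hindered α-amino ketone enolate.
- Fallback, from 9 back to the route at 11: iBu2AlH (toluene, −78 °C) reduces 9 to the aldehyde F5. Wittig reaction with Ph3P=CHOMe (from the phosphonium chloride and KN(SiMe3)2) gives the enol ether F6. Aqueous HCl in THF hydrolyses the enol ether and the silyl ether to the hydroxy aldehyde F7. Pinnick oxidation (NaClO2, NaH2PO4, 2-methylbut-2-ene) gives the amino acid F8, and HCl/MeOH esterifies it to 11.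

Step 12.
- Most likely to go wrong: ring opening toward C3 instead of C4 if a radical pathway competes with the electrophilic one, or further bromination α to the new ketone.
- Fallback, from 18 back to the route at 21: aerobic oxidation with Pd(OAc)2 and pyridine under O2 in toluene at 80 °C opens each cyclopropanol at the same C2–C4 bond (β-carbon elimination, then β-hydride elimination), giving the bis(isopropenyl ketone) F9. TFA and then K2CO3 in MeOH, as in step 13, remove Boc and close both rings by aza-Michael addition to give 21.

## Further compounds

F1 | step 10 | macrocyclic bis(N-methoxy-N-methylamide), N-benzyl | CON(C)C(=O)[C@@H]1CCCCC[C@H]2CCCN(Cc3ccccc3)[C@@H]2[C@H](C(=O)N(C)OC)CCCCC[C@H]4CCCN(Cc5ccccc5)[C@@H]41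
F2 | step 10 | macrocyclic bis(ethyl ketone), N-benzyl | CCC(=O)[C@@H]1CCCCC[C@H]2CCCN(Cc3ccccc3)[C@@H]2[C@H](C(=O)CC)CCCCC[C@H]4CCCN(Cc5ccccc5)[C@@H]41
F3 | step 10 | macrocyclic bis(amino ethyl ketone), N–H | CCC(=O)[C@@H]1CCCCC[C@H]2CCCN[C@@H]2[C@H](C(=O)CC)CCCCC[C@H]4CCCN[C@@H]41
F4 | step 9 | methyl (2R)-7-[(2R,3S)-1-benzyl-2-(2-methoxy-2-oxoethyl)piperidin-3-yl]-2-[(2S,3S)-1-benzyl-3-(5-hydroxypentyl)piperidin-2-yl]heptanoate | COC(=O)C[C@H]1N(Cc2ccccc2)CCC[C@@H]1CCCCC[C@@H](C(=O)OC)[C@H]3N(Cc4ccccc4)CCC[C@@H]3CCCCCO
F5 | step 7 | (2S,3S)-1-benzyl-3-[5-(tert-butyldimethylsilyloxy)pentyl]piperidine-2-carbaldehyde | O=C[C@H]1N(Cc2ccccc2)CCC[C@@H]1CCCCCO[Si](C)(C)C(C)(C)C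
F6 | step 7 | (2S,3S)-1-benzyl-2-[(E)-2-methoxyethenyl]-3-[5-(tert-butyldimethylsilyloxy)pentyl]piperidine (E isomer of an E/Z mixture drawn) | CO/C=C/[C@H]1N(Cc2ccccc2)CCC[C@@H]1CCCCCO[Si](C)(C)C(C)(C)C
F7 | step 7 | 2-[(2R,3S)-1-benzyl-3-(5-hydroxypentyl)piperidin-2-yl]acetaldehyde | O=CC[C@H]1N(Cc2ccccc2)CCC[C@@H]1CCCCCO
F8 | step 7 | 2-[(2R,3S)-1-benzyl-3-(5-hydroxypentyl)piperidin-2-yl]acetic acid | OC(=O)C[C@H]1N(Cc2ccccc2)CCC[C@@H]1CCCCCO
F9 | step 12 | N,N′-di-Boc macrocyclic bis(isopropenyl ketone) | C=C(C)C(=O)[C@@H]1CCCCC[C@H]2CCCN(C(=O)OC(C)(C)C)[C@@H]2[C@H](C(=O)C(C)=C)CCCCC[C@H]4CCCN(C(=O)OC(C)(C)C)[C@@H]41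
A1 | alternative 1 | tert-butyl (2S,3S)-3-[5-(tert-butyldimethylsilyloxy)pentyl]-1,2,3,6-tetrahydropyridine-2-carboxylate | CC(C)(C)OC(=O)[C@H]1NCC=C[C@@H]1CCCCCO[Si](C)(C)C(C)(C)C
A2 | alternative 1 | tert-butyl 2-[(2S)-2-[(1Z)-7-(tert-butyldimethylsilyloxy)hept-1-en-1-yl]aziridin-1-yl]acetate | CC(C)(C)OC(=O)CN1C[C@@H]1/C=C\CCCCCO[Si](C)(C)C(C)(C)C
A3 | alternative 2 | macrocyclic bis(vinylogous amide) with C1=C9a double bonds (3R,9S in each half) | C[C@@H]1CN2CCC[C@@H]3CCCCCC4=C5N(C[C@@H](C)C4=O)CCC[C@@H]5CCCCCC(C1=O)=C32
A4 | alternative 2 | 16-membered macrocyclic bis(1-piperideine), 9S in each half | C1C2=NCCC[C@@H]2CCCCCCC3=NCCC[C@@H]3CCCCC1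
A5 | alternative 2 | methyl 3-chloro-2-methylpropanoate (racemic) | COC(=O)C(C)CCl
A6 | alternative 3 | 16-membered E,E-diene, ring A as C6 lactam, C2 as dioxolane | C[C@@H]1CN2C(=O)CC[C@@H]3CC/C=C/C[C@H]4C6(OCCO6)[C@H](C)CN5C(=O)CC[C@H](CC/C=C/C[C@@H](C17OCCO7)[C@H]32)[C@@H]45
A7 | alternative 3 | 18-membered bis(sulfone), ring A as C6 lactam, C2 as dioxolane | C[C@@H]1CN2C(=O)CC[C@@H]3CCCS(=O)(=O)CC[C@H]4C6(OCCO6)[C@H](C)CN5C(=O)CC[C@H](CCCS(=O)(=O)CC[C@@H](C17OCCO7)[C@H]32)[C@@H]45
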